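**Assumption:** the SMILES decodes as (2R,3S,4R) on the oxolane (O1, C2 = CHAr, C3 = CHCH2OH, C4 = C(OH)CH2Ar, C5 = CH2). This means 2-aryl and 3-CH2OH are trans, 3-CH2OH and 4-benzyl are cis, and the 4-OH sits on the aryl face. These locants are also used for the acyclic precursors. Diethyl (R)-malate and both benzylic alcohols are taken as catalogue chemicals.

## Retrosynthetic overview
1. The target comes from its mono-O-benzyl ether. The oxolane, the only ring of the target, is closed second to last by forming O1–C2 from an open-chain phenolic triol, using anodic, DDQ-relayed dehydrogenation through a p-quinone methide.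
2. The triol comes from one exhaustive LiAlH4 reduction of a fully substituted dioxolanone acid. This step also frees the one phenol that must be oxidised.
3. The C4–CH2Ar′ bond comes from benzylation of a t-Bu-dioxolanone enolate (self-regeneration of the malate stereocentre). The dioxolanone is a temporary ring, made in step 5 and destroyed in step 8.
4. The C3–CH2Ar bond comes from Fráter–Seebach anti-alkylation of diethyl (R)-malate, which supplies C5–C4–C3–CH2OH and the C4 configuration.
5. The two differently protected vanillyl bromides come from vanillyl alcohol and O-benzylvanillyl alcohol.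

## Route

**Step 1**
Reactants: 1 vanillyl alcohol (4-hydroxy-3-methoxybenzyl alcohol); 2 N,N-diethylcarbamoyl chloride
Product: 3, 4-(hydroxymethyl)-2-methoxyphenyl N,N-diethylcarbamate
Conditions: NaH (1.0 equiv), THF, 0 °C; then 2, 0 °C → rt
Reagents that add atoms: N,N-diethylcarbamoyl chloride (2), CCN(CC)C(=O)Cl
Why: Chemoselective O-carbamoylation of the phenoxide (phenol pKa ~10 versus alcohol ~16) installs a group that survives amide bases, LiOH and acid but is removed by LiAlH4 in step 8.

**Step 2**
Reactants: 3
Product: 4, 4-(bromomethyl)-2-methoxyphenyl N,N-diethylcarbamate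
Conditions: PBr3 (0.4 equiv), CH2Cl2, 0 °C
Reagents that add atoms: phosphorus tribromide, BrP(Br)Br
Why: This is a standard benzylic alcohol to bromide substitution, and the acylated phenol oxygen damps ring donation so the bromide can be handled.

**Step 3**
Reactants: 5 diethyl (R)-malate; 4
Product: 6, diethyl (2R,3S)-3-{[4-(diethylcarbamoyloxy)-3-methoxyphenyl]methyl}-2-hydroxybutanedioate (anti)
Conditions: LiHMDS (2.1 equiv), THF, −78 → −20 °C; 4, −78 → 0 °C
Reagents that add atoms: only reactant 4, COc1cc(CBr)ccc1OC(=O)N(CC)CC
Why: In this Fráter–Seebach alkylation the chelated alkoxide-enolate dianion is benzylated anti to the C–O bond (about 9:1, separable), so the purchased carbinol centre (future C4) sets future C3.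

**Step 4**
Reactants: 6
Product: 7, (2R,3S)-3-{[4-(diethylcarbamoyloxy)-3-methoxyphenyl]methyl}-2-hydroxybutanedioic acid
Conditions: LiOH·H2O (5 equiv), THF/H2O 3:1, 0 °C → rt; 1 M HCl to pH 2
Reagents that add atoms: water/hydroxide, O
Why: Mild ester saponification cleaves both ethyl esters without cleaving the N,N-dialkyl aryl carbamate and without epimerising C3.

**Step 5**
Reactants: 7; 8 pivalaldehyde
Product: 9, (2S)-2-[(2R,4R)-2-tert-butyl-5-oxo-1,3-dioxolan-4-yl]-3-[4-(diethylcarbamoyloxy)-3-methoxyphenyl]propanoic acid (t-Bu cis to the side chain)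
Conditions: t-BuCHO (3 equiv), TsOH·H2O and H2SO4 (cat.), CH2Cl2/pentane, reflux with water removal; recrystallise
Reagents that add atoms: pivalaldehyde (8), CC(C)(C)C=O
Why: In this Seebach dioxolanone acetalisation the α-hydroxy acid closes the five-membered acylal in preference to the six-membered alternative, and thermodynamic control places t-Bu cis to the side chain, copying the C4 configuration into the acetal centre.

**Step 6**
Reactants: 10, 4-(benzyloxy)-3-methoxybenzyl alcohol
Product: 11, 4-(benzyloxy)-3-methoxybenzyl bromide
Conditions: PBr3 (0.4 equiv), Et2O, 0 °C; use fresh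
Reagents that add atoms: phosphorus tribromide, BrP(Br)Br
Why: This is a standard benzylic bromination.

**Step 7**
Reactants: 9; 11
Product: 12, (2S)-2-{(2R,4R)-4-[4-(benzyloxy)-3-methoxybenzyl]-2-tert-butyl-5-oxo-1,3-dioxolan-4-yl}-3-[4-(diethylcarbamoyloxy)-3-methoxyphenyl]propanoic acid
Conditions: LiHMDS (2.2 equiv), THF, −78 °C, 1 h; 11 (1.2 equiv), −78 → −30 °C; aq. citric acid
Reagents that add atoms: only reactant 11, COc1cc(CBr)ccc1OCc1ccccc1
Why: In this self-regeneration-of-stereocentres alkylation the planar dioxolanone enolate (the carboxylate shields C3–H) is benzylated anti to t-Bu, where H was, giving net retention and the quaternary C4 (R) as essentially one isomer.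

**Step 8**
Reactants: 12
Product: 13, (2R,3R)-2-{[4-(benzyloxy)-3-methoxyphenyl]methyl}-3-[(4-hydroxy-3-methoxyphenyl)methyl]butane-1,2,4-triol
Conditions: LiAlH4 (8 equiv), THF, 0 °C → reflux; Rochelle salt, pH ~6 work-up
Reagents that add atoms: none
Why: Exhaustive hydride reduction converts CO2H to CH2OH, opens the acylal to C5H2OH and the free C4–OH (t-BuCHO leaves as neopentyl alcohol), and cleaves the aryl carbamate to the phenol, without touching any stereocentre or the aryl benzyl ether (the C3 descriptor changes only through CIP priorities).

**Step 9 (key step)**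
Reactants: 13
Product: 14, (3R,4S,5R)-3-[4-(benzyloxy)-3-methoxybenzyl]-5-(4-hydroxy-3-methoxyphenyl)-4-(hydroxymethyl)oxolan-3-ol
Conditions: DDQ (10 mol %), 2,6-lutidine (2.5 equiv), 4 Å MS, nBu4NPF6 (0.1 M), CH2Cl2/MeCN 1:1, 5 mM, Ar; divided cell, RVC anode, Pt cathode (catholyte AcOH/MeCN/electrolyte); +0.70 V vs Ag/AgCl, 2.0–2.1 F mol⁻¹, 0 °C → rt
Reagents that add atoms: none (net loss of H2)
Why: Proposed new method: anodically recycled DDQ acts as a hydride/proton shuttle for a phenol-selective dehydrogenative C(sp3)–H/O–H cycloetherification; DDQ removes the O–H and the para-benzylic C2–H of the only free guaiacol to give the p-quinone methide, the C5–OH adds 5-exo-trig to its exocyclic carbon (the C4–OH and the CH2OH could only form oxetanes), and rearomatisation drives closure while DDQH⁻ is re-oxidised at a potential too low to touch the O-benzylated ring (Ep about +1.3 V), whose β-hydroxy benzylic position is prone to fragmentation, and too low for electrode-fouling direct phenol oxidation; C2 is set R because the envelope transition state places the aryl group trans to the C3 CH2OH and anti to the C4 benzyl group; lutidine blocks the acid-triggered Friedel–Crafts route to aryltetralins and charge control limits over-oxidation of the product C2–H; the closest known reaction types are stoichiometric DDQ or Ag2O quinone-methide cyclisations of 4-alkylphenols and anodic DDQ regeneration in dehydrogenative arene couplings, neither shown for catalytic electrochemical ring closure of an unprotected polyol.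

**Step 10**
Reactants: 14
Product: 15, target, (3R,4S,5R)-5-(4-hydroxy-3-methoxyphenyl)-3-[(4-hydroxy-3-methoxyphenyl)methyl]-4-(hydroxymethyl)oxolan-3-ol
Conditions: H2 (1 atm), 10% Pd/C, EtOAc, rt, stop at full conversion (about 1–2 h)
Reagents that add atoms: none
Why: Hydrogenolysis of the aryl benzyl ether is much faster in neutral EtOAc than cleavage of the hindered cyclic C2–O bond, and no stereocentre is affected.

**Stereocentres:** C4 is bought in 5 and relayed through the acetal (steps 5 and 7). C3 is set by C4 in step 3. C2 is set by C3 and C4 in step 9.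

## Compound list
| No. | Name | SMILES | Role |
|---|---|---|---|
| 1 | vanillyl alcohol | COc1cc(CO)ccc1O | starting material |
| 2 | N,N-diethylcarbamoyl chloride | CCN(CC)C(=O)Cl | starting material |
| 3 | 4-(hydroxymethyl)-2-methoxyphenyl diethylcarbamate | COc1cc(CO)ccc1OC(=O)N(CC)CC | intermediate |
| 4 | 4-(bromomethyl)-2-methoxyphenyl diethylcarbamate | COc1cc(CBr)ccc1OC(=O)N(CC)CC | intermediate |
| 5 | diethyl (R)-malate | CCOC(=O)C[C@@H](O)C(=O)OCC | starting material |
| 6 | diethyl (2R,3S)-3-arylmethyl-malate | CCOC(=O)[C@H](O)[C@H](Cc1ccc(OC(=O)N(CC)CC)c(OC)c1)C(=O)OCC | intermediate |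
| 7 | (2R,3S)-diacid | OC(=O)[C@H](O)[C@H](Cc1ccc(OC(=O)N(CC)CC)c(OC)c1)C(=O)O | intermediate |
| 8 | pivalaldehyde | CC(C)(C)C=O | starting material |
| 9 | cis-(2R,4R)-dioxolanone acid | CC(C)(C)[C@H]1OC(=O)[C@@H]([C@H](Cc2ccc(OC(=O)N(CC)CC)c(OC)c2)C(=O)O)O1 | intermediate |
| 10 | 4-(benzyloxy)-3-methoxybenzyl alcohol | COc1cc(CO)ccc1OCc1ccccc1 | starting material |
| 11 | 4-(benzyloxy)-3-methoxybenzyl bromide | COc1cc(CBr)ccc1OCc1ccccc1 | intermediate |
| 12 | C4-benzylated dioxolanone acid | CC(C)(C)[C@H]1OC(=O)[C@@](Cc2ccc(OCc3ccccc3)c(OC)c2)([C@H](Cc2ccc(OC(=O)N(CC)CC)c(OC)c2)C(=O)O)O1 | intermediate |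
| 13 | (2R,3R)-phenolic triol | OC[C@@](O)(Cc1ccc(OCc2ccccc2)c(OC)c1)[C@@H](CO)Cc1ccc(O)c(OC)c1 | intermediate |
| 14 | mono-O-benzyl oxolane | COc1cc(C[C@]2(O)CO[C@@H](c3ccc(O)c(OC)c3)[C@@H]2CO)ccc1OCc1ccccc1 | intermediate |
| 15 | target | COc1cc(C[C@]2(O)CO[C@@H](c3ccc(O)c(OC)c3)[C@@H]2CO)ccc1O | target |

## Step count
- **Total steps:** 10.
- **Longest linear sequence:** 9 (steps 1, 2, 3, 4, 5, 7, 8, 9, 10), of which 7 are from diethyl (R)-malate.

## Steps most likely to fail
1. **Step 9 (new electrocatalytic ring closure).**
   - Risks: over-oxidation at the product C2–H, phenoxyl dimerisation, spirodienone formation through the CH2OH, and Friedel–Crafts closure to an aryltetralin.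
   - Fallback (known chemistry): give up direct C–H/O–H coupling and work stepwise. Use stoichiometric DDQ in wet dioxane to take the phenolic benzylic position of 13 to the C2 carbinol or ketone, reduce with NaBH4, then close by mild-acid cyclodehydration of the p-hydroxybenzylic alcohol. This is the classical closure of 7,9′-epoxylignans and favours the 2,3-trans isomer.
2. **Step 7 (quaternary centre formed next to a tertiary carbon).**
   - Risks: low conversion or enolate decomposition.
   - Fallback: change the controlling element from the acetal to a ring. Reduce the acid of 9 with BH3·THF, then translactonise under acid (losing t-BuCHO) to the cis-α-hydroxy-β-arylmethyl-γ-butyrolactone. Benzylate its LDA dianion with 11 anti to the β-substituent, which is the known entry to α-hydroxy-α,β-dibenzylbutyrolactone lignans. LiAlH4 then gives the same 13.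
3. **Step 10 (debenzylation versus C2–O hydrogenolysis).**
   - Risk: ring opening back to the open-chain triol.
   - Fallback: change the protecting-group plan. Carry the C4-benzyl arene as its TIPS ether, with the bromide made from TIPS-vanillin by NaBH4 and then CBr4/PPh3. This ether also survives LiHMDS and LiAlH4 and still masks that phenol in step 9. Finish non-reductively with TBAF/AcOH.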